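Late in the run the charge should stand as target or side product, and one side product swallows one starting material and one target, so the final level of target is what a race for starting material leaves.

    starting material + free catalyst ⇌ catalyst intermediate A (K1 = 320 /M, k1 = 31 /M/s)
    catalyst intermediate A → free catalyst + target (k2 = 0.73 /s)
    second substrate + free catalyst ⇌ catalyst intermediate B (K3 = 480 /M, k3 = 39 /M/s)
    catalyst intermediate B → free catalyst + second product (k4 = 0.82 /s)
    solid substrate ⇌ starting material, rate k5*(cs5 - [starting material]) while solid is left; crystals form when [starting material] > cs5 (cs5 = 0.050 M, k5 = 0.13 /s)
    2 free catalyst ⇌ resting dimer, settled at all times (K6 = 150 /M)
    starting material + target → side product (k7 = 0.35 /M/s)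

solid substrate 0.10 M; second substrate 0.0500 M; free catalyst 5.0 mM; time 2.0 min

* target at 2.0 min, in percent of the solid substrate charged
* the change that raises the amount of target at 2.0 min, in percent of the solid substrate charged most ("none" if none brings more than 2 percentage points) (midnight / winter / summer / none)
* amount of target at 2.0 min, in percent of the solid substrate charged, after midnight

- midnight: doubling the solubility in step 5, all else as stated
- winter: doubling the dissolution coefficient of step 5, all else as stated
- summer: doubling the amount of free catalyst, all else as stated

- in percentages every species weighs as the solid substrate in it: one side product counts as two
- a step written with two of one species runs at k times the square of its concentration and takes two of it each time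
- as a solid, counted per litre of solution: solid substrate
- at the start none of the solid substrate is in solution
- run time (flask): 2.0 min

In this reckoning the race has two lanes. The catalyst takes starting material at keff[free catalyst], where keff = 27.4 /M/s is k1 times the chance that catalyst intermediate A goes on rather than back; target takes it at k7[target]. Free catalyst has a top value, 2.74 mM, when resting dimer is its lone partner. With starting material at solubility and second substrate at charge, each free catalyst has 4.04 bound ones beside it, and free catalyst sinks to 0.940 mM. The midpoint, 1.84 mM, serves as working value.

So the branch number ρ = k7·[solid charge]/(keff·[working free catalyst]) = 0.695, a selectivity factor, sets the level. With p the target as a fraction of the charge, each starting material spent yields (1 − ρp)/(1 + ρp) target. Integration over the charge gives −p − (2/ρ)·ln(1 − ρp) = 1, hence p = 61.9%.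

The curve starts flat, for the solution half fills in 5.33 s. It then climbs at about 0.772 /min of the charge. The knee follows near 0.802 min, earlier than 2.0 min, and the curve lies flat afterwards. The coefficient k5 does not stand in ρ, but cs5 does, through the bound count: doubled, it gives 5.91 bound ones, a low free catalyst of 0.702 mM and ρ = 0.742, so midnight should lower the level to p = 60.4%. Summer lifts the top value of free catalyst to 4.34 mM, lowers ρ, and is this reckoning's choice.

The forecast gives 55%, lower than this reckoning, with 57% after midnight and summer as its choice, since “doubling the catalyst speeds productive turnover relative to the side reaction”.

The flask gives 62.4%, 59.3% after midnight, and summer gains most at 13 percentage points. The forecast's figure is what [second substrate] held at its starting value gives. At 2.00 min this flask holds 37.5% as side product and 0.0405% as starting material. At the working free catalyst, an estimate and not the free catalyst of the end, ρ puts the side lane of this flask at ρp = 0.434 of the catalyst lane for the level it reached. The neighbour flask with 0.040 M of solid substrate has ρ = 0.278 at the same working free catalyst, hence p = 79.3%, and that flask stands at 80.9%.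

(The rate constants were chosen freely; the flask was simulated.)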